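The runs are calculated with made-up constants, and the scatter is random.

Reagent is conserved. By the proposed steps each side product holds one reagent and each target two, and the rest is free or in intermediate. So unspent reagent, as a fraction of the substrate charged, is the charge minus side product minus 2 target.

all flasks: substrate 20 mM

| charge | reagent | remark | time |
|---|---|---|---|
| south | 0.50 equiv | run made earlier |  |
| flask | 1.00 equiv |  | 2.5 d |

- south (time / h: side product / %, target / %, substrate / %): 1.00: 12.6, 8.8, 19.6; 3.00: 21.1, 10.8, 6.8; 6.00: 22.8, 11.4, 3.7; 8.00: 24.5, 11.7, 2.4; 12.0: 24.5, 11.4, 1.7

(readings scatter by 0.3 percentage points)

- a species is counted by the substrate in it: one homo dimer counts as two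
- amounts and yields of target count crystals too
- given per volume of solution although it is solid: crystals
- the earlier runs were read with a standard deviation of 0.3 percentage points
- steps that have been proposed: crystals <-> target; 2 substrate -> homo dimer; intermediate -> side product; substrate + reagent <-> intermediate; reagent + intermediate -> target

* ratio of side product to target at 10 min
* ratio of side product to target at 3.0 h
* ratio of side product to target at 2.5 d

Two chemists dispute this flask. The first says the flask has a full equivalent of reagent, so reagent can be treated as constant and the ratio frozen. The second says unspent reagent falls, so the ratio climbs.

Both use one number, the branch number b (a selectivity factor): side product made per target made, times unspent reagent. In the south run, unspent reagent falls from 0.50 equiv to 0.198 by 1.00 h. Taking the geometric middle of that interval, the readings give b = 0.451.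

The first chemist therefore expects 0.451 at every time. The second points out that the south ratio rose from 1.43 to 2.15.

I side with the second. Freeze b and let reagent move, with intermediate small. From charge c down to r left, side product is then b/2 · ln((b+2c)/(b+2r)).

I still need r. The south run had captured 35.9% of its substrate by 12.0 h, and 1.7% still stood as substrate; I book the rest as homo dimer. I take the odds of capture in proportion to the reagent charge, which gives this flask a share of 0.528. Trying r = 0.200 gives side product 0.238 and target 0.281. Together those make 0.519 against that share, so my final ratio is 0.847.

The forecast says 0.5, 0.72 and 0.79, with this remark: “Crystals are counted with target, so they don't affect the ratio.”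

The flask gives 0.424, 0.852 and 0.922.

    crystals ⇌ target, rate k1*(cs1 - [target]) while solid is left; crystals form when [target] > cs1 (solubility = 0.220 mM, k = 0.0890 s⁻¹)
    2 substrate → homo dimer (k = 0.0180 M⁻¹ s⁻¹)
    intermediate → side product (k = 3.30 × 10⁻⁴ s⁻¹)
    substrate + reagent ⇌ intermediate (K = 1900 M⁻¹, k = 0.0350 M⁻¹ s⁻¹)
    reagent + intermediate → target (k = 0.0490 M⁻¹ s⁻¹)

In this flask the ratio stands higher at 2.5 d than at 10 min, so the second view stands. The first keeps the opening, where the flask shows 0.424 at 10 min against its 0.451. At 2.50 d this flask holds substrate 0% and unbound reagent 11.1%, each of its own charge. The neighbour flask charged with 0.400 equiv of reagent ends with 2.28% of that reagent unbound, and b then gives side product 22.1%. That neighbour flask holds 23.1% of side product.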